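The ratio Y of target P formed to substrate A consumed, Y = P/(100 − A), with both in percent of the substrate charged, is the selectivity that turns a conversion into a yield.

in all of them: precatalyst 15 mol%
- grey: substrate 1.3 M; coupling partner 1.1 equiv; temperature 45 °C; run made earlier
- red: substrate 2.1 M; coupling partner 1.1 equiv; temperature 62 °C; run made earlier
- Saturday's: substrate 0.95 M; coupling partner 1.10 equiv; temperature 50 °C; time 6.0 d
- Friday's: substrate 0.95 M; coupling partner 1.10 equiv; temperature 75 °C; time 6.0 d

| run | time / d | catalyst intermediate D / % | substrate / % | target / % | catalyst intermediate C / % |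
|---|---|---|---|---|---|
| grey | 1.04 | 1.5 | 85.3 | 1.4 | 0.9 |
| grey | 2.08 | 0.7 | 67.3 | 8.4 | 1.1 |
| grey | 3.00 | 0.4 | 53.8 | 14.6 | 1.3 |
| grey | 4.00 | 2.0 | 42.4 | 21.9 | 3.4 |
| grey | 5.00 | 2.0 | 33.5 | 29.3 | 3.6 |
| grey | 6.00 | 2.5 | 25.8 | 35.1 | 3.4 |
| grey | 8.00 | 3.9 | 10.6 | 48.5 | 2.0 |
| red | 0.333 | 1.9 | 61.1 | 7.5 | 1.8 |
| red | 0.500 | 1.6 | 47.6 | 16.3 | 2.6 |
| red | 0.625 | 3.6 | 38.7 | 22.2 | 2.3 |
| red | 1.25 | 2.0 | 16.2 | 41.1 | 2.4 |
| red | 1.67 | 1.9 | 6.1 | 47.5 | 2.8 |
| red | 3.00 | 1.9 | 1.8 | 58.3 | 0.1 |
| red | 4.00 | 2.2 | 1.5 | 58.5 | 0 |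

(readings scatter by 1 percentage point)



- which of these there is most of at the end, counted by the substrate in it, Saturday's (catalyst intermediate D / catalyst intermediate C / target / substrate)
- which of these there is most of at the end, counted by the substrate in it, Friday's (catalyst intermediate D / catalyst intermediate C / target / substrate)
- the largest of these amounts at the end, in percent of the substrate charged, Saturday's
- the largest of these amounts at the end, in percent of the substrate charged, Friday's

The last grey reading gives Y_grey, target over substrate consumed, as 0.543; the last red reading gives 0.594. Earlier in grey, Y reads lower, 0.473 at 6.00 d, so this reckoning holds Y at its late values, between those two last readings, and the next question is how much substrate Saturday's consumes.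

Between 3.00 d and 6.00 d in grey and between 0.333 d and 1.25 d in red, substrate falls roughly pseudo-first-order, with rate constant k = 0.245 d⁻¹ in grey and 1.45 d⁻¹ in red, as read from those readings. Those runs changed temperature and concentration together, so k is bracketed: independent of concentration, or proportional to it. Saturday's lies 0.294 of the way from grey's temperature to red's. Interpolating ln k gives 0.262 d⁻¹ to 0.413 d⁻¹, which leaves 8.39% to 20.7% substrate.

Does target lead? Y_grey gives 43.0% to 49.7%, above the highest substrate figure.

Friday's, extrapolated by the smaller bracket, has k = 1.77 d⁻¹, so its time spans 15.3 half-lives. This reckoning then puts target on Friday's at Y itself, 54.3% to 59.4%.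

The forecast names target on Saturday's at 42%, just below the 43.0% reckoned here as the lower end, and target on Friday's at 58%, inside the range reckoned here for Friday's. Its ground for Saturday's is “target ≈ 0.8 × (consumed − 30)”.

Saturday's ends with target 46.7% and substrate 16.1%, Friday's with target 54.9% and substrate 0.313%.

    coupling partner + free catalyst → catalyst intermediate A (k = 0.330 M⁻¹ h⁻¹, Ea = 69.0 kJ mol⁻¹)
    catalyst intermediate A → catalyst intermediate B (k = 0.414 h⁻¹, Ea = 113 kJ mol⁻¹)
    substrate + catalyst intermediate B ⇌ catalyst intermediate C (K = 1.67 M⁻¹, k = 0.508 M⁻¹ h⁻¹, Ea = 66.0 kJ mol⁻¹, ΔH = −69.0 kJ mol⁻¹)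
    catalyst intermediate C ⇌ catalyst intermediate D (K = 5.70, k = 0.383 h⁻¹, Ea = 104 kJ mol⁻¹, ΔH = −43.0 kJ mol⁻¹)
    catalyst intermediate D ⇌ free catalyst + target (K = 0.610 M, k = 0.510 h⁻¹, Ea = 99.0 kJ mol⁻¹, ΔH = 5.00 kJ mol⁻¹)
    2 substrate → self-condensation product (k = 0.00399 M⁻¹ h⁻¹, Ea = 81.0 kJ mol⁻¹)
    coupling partner + precatalyst → free catalyst + spent reagent (k = 0.0190 M⁻¹ h⁻¹, Ea = 88.0 kJ mol⁻¹)
    (constants at 50 °C)

Y_grey times the substrate consumed gives 45.5% for Saturday's, against the 46.7% found. Target's lead on Saturday's depends on the time: at 3.00 d that flask's substrate stood at 45.6%, above target at 22.1%, so at a stop there the forecast's choice is wrong. On Friday's, Y_grey gives 54.1%, against the 54.9% found.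

The earlier runs and the new flask come from a simulation with made-up constants, noise included.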